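Target numbering: C1 (CH‑isobutenyl), C2 (CH2), C3 (CHMe), C4 (CH‑CH2OAr), C5 (quaternary: Me, CH2CH2CO2H). The retrosynthesis cuts the aryl O–CH2 bond and the isobutenyl C=C, reconnects the acid carbon to the isobutenyl CH as a cyclohexanone, then cuts C3–CH3, C4–CH2O, and last the C5–chain and C1–CH bonds.
Enabling feature: ring carbons C1–C5, the C5 methyl, the three acid‑chain carbons and the isobutenyl CH are the ten carbons of the Hajos–Parrish ketone opened between the acid carbon and the isobutenyl CH. C5 is its angular carbon, C4 its free cyclopentanone carbonyl and C1 its enone β‑carbon.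
Forward order: the cyclopentane is bought as the dione and step 1 closes a temporary cyclohexenone on it. C4 and C3 are substituted while C1 is still trigonal, hydrogenation fixes C1, and ozonolysis of the Δ4 enol ether opens the six‑membered ring. Olefination, etherification with umbelliferone and saponification finish the synthesis.
Stereochemistry: C5 comes from (R)‑proline, which chooses between two enantiotopic carbonyls. C3 comes from cuprate attack anti to the angular methyl, and C4 from protonation and equilibration to the trans ester. C1 comes from cis‑selective hydrogenation, with the six‑membered ring holding acid chain and isobutenyl carbon cis.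

Key step: step 1

Convention (remark on the chemistry): bicyclic compounds carry hydrindane numbering. C7a = target C5, C3a = C1, C3 = C2, C2 = C3, C1 = C4; C7, C6 and C5 are the acid chain and C4 is the isobutenyl CH. β is the face of the 7a‑methyl group and α the opposite face.

Step 1
Reactants: 1 2-methylcyclopentane-1,3-dione; 2 but-3-en-2-one
Product: 5 (R)-Hajos–Parrish ketone, via triketone 3 (not isolated), via cis-ketol 4 (not isolated)
Conditions: 2 (1.5 equiv), (R)-proline (cat.), DMF, rt; then conc. H2SO4 (cat.) in DMF, 95 °C, same flask; recrystallisation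
Reagents that add atoms: none
Why: Mechanism: the enol of 1 adds to 2 (Michael addition, forming the C5–chain bond) to give the prochiral triketone 3, (R)-proline condenses with its side-chain methyl ketone to an enamine whose CH2 terminus attacks one ring carbonyl (forming the C1–CH bond) to give cis-ketol 4, and acid-catalysed dehydration gives enone 5. The closest known reaction type is the Hajos–Parrish–Eder–Sauer–Wiechert reaction in its one-flask proline Robinson annulation form. The one ring closed, the temporary cyclohexenone, arises by a 6-(enolendo)-exo-trig aldol addition. The one lasting stereocentre, C7a (target C5), is controlled by the catalyst: in the chair-like transition state the carboxylic acid of the proline enamine hydrogen-bonds to, and thereby activates, only one of the two enantiotopic ring carbonyls, and (R)-proline leads to the (R)-enedione (the carbinol centre of 4 is lost on dehydration). The step needs group selectivity between the two ring carbonyls and site selectivity for the methyl ketone as the donor; the mirror symmetry of 3 leaves the first entirely to the catalyst, and the second is secured because only the enamine of the unhindered side-chain ketone can reach a ring carbonyl through a six-membered transition state. The attacked carbonyl becomes C1 and the untouched one C4, so the two positions are chemically different from here on.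

Step 2
Reactants: 5 (R)-Hajos–Parrish ketone
Product: 6 (7aR)-dithiolane ketone (5 with C5=O converted into a spiro-1,3-dithiolane; C3a=C4 kept, C1 ketone free)
Conditions: HSCH2CH2SH (1.05 equiv), p-TsOH (cat.), AcOH, rt
Reagents that add atoms: ethane-1,2-dithiol, SCCS
Why: Acid-catalysed thioketalisation is known to pick the enone carbonyl of such enediones, which reacts through a delocalised allylic thionium ion without moving the C3a=C4 double bond, while the C1 carbonyl is shielded by the adjacent quaternary C7a; the mask keeps C3a trigonal and removes the competing acidic and electrophilic sites of the enone for steps 3 to 6.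

Step 3
Reactants: 6 (7aR)-dithiolane ketone
Product: 7 (7aR)-enol triflate (C1(OTf)=C2; C3a=C4 and dithiolane kept)
Conditions: KHMDS, THF, −78 °C; PhNTf2, −78 → 0 °C; aq NH4Cl
Reagents that add atoms: N-phenylbis(trifluoromethanesulfonimide), O=S(=O)(N(c1ccccc1)S(=O)(=O)C(F)(F)F)C(F)(F)F
Why: C7a is quaternary, so the C1 ketone can enolise only towards C2 and O-sulfonylation of the potassium enolate with PhNTf2 gives a single enol triflate, as is routine for the analogous 17-keto steroids.

Step 4
Reactants: 7 (7aR)-enol triflate
Product: 8 methyl (7aR)-enoate (CO2Me on C1 of the C1=C2 double bond; C3a=C4 and dithiolane kept)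
Conditions: Pd(OAc)2 (cat.), dppf (cat.), CO (1 atm), MeOH, Et3N, DMF, 50 °C
Reagents that add atoms: carbon monoxide, [C-]#[O+]; methanol, CO
Why: Palladium-catalysed alkoxycarbonylation of an enol triflate (oxidative addition, CO insertion, methanolysis), a reaction worked out on hindered steroidal 17-enol triflates, forms the bond from target C4 to its exocyclic carbon and at the same time creates the acceptor for step 5; a chelating phosphine keeps palladium from being tied up by the thioketal sulfur.

Step 5
Reactants: 8 methyl (7aR)-enoate
Product: 9 methyl (1R,2S,7aS)-2,7a-dimethyl-5,5-(ethylenedithio)-2,3,5,6,7,7a-hexahydro-1H-indene-1-carboxylate (2-Me α, trans to 7a-Me; 1-CO2Me β, cis to 7a-Me)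
Conditions: Me2CuLi (MeLi, CuI), Et2O, −20 → 0 °C; aq NH4Cl; then NaOMe (cat.), MeOH, rt
Reagents that add atoms: lithium dimethylcuprate, [Li+].C[Cu-]C
Why: Organocuprate conjugate addition to a cyclopentene-1-carboxylate: with C3a still trigonal the bicycle is nearly flat and its pseudoaxial 7a-methyl group blocks the β-face, so methyl enters C2 from the α-face (the 16α-methylation pattern of 16-dehydro steroids, setting target C3), and protonation of the enolate from the same open face, backed by methoxide equilibration, leaves the ester β, trans to the new methyl group (setting target C4).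

Step 6
Reactants: 9 methyl ester
Product: 10 (1R,2S,7aS)-1-hydroxymethyl-2,7a-dimethyl dithiolane (CH2OH β, 2-Me α, C3a=C4 kept)
Conditions: LiAlH4, THF, 0 °C; H2O work-up
Reagents that add atoms: none
Why: Lithium aluminium hydride reduces even this flanked ester to the primary alcohol, whereas the thioketal and the unactivated trisubstituted alkene are inert and no stereocentre is acidic once the alkoxide has formed.

Step 7
Reactants: 10 primary alcohol
Product: 11 (1R,2S,7aS)-tert-butyldimethylsilyl ether of 10
Conditions: TBSCl, imidazole, DMF, rt
Reagents that add atoms: tert-butyldimethylsilyl chloride, CC(C)(C)[Si](C)(C)Cl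
Why: Standard silylation of a primary alcohol; the TBS ether is chosen because it should survive neutral thioketal hydrolysis, hydrogenation in ethyl acetate, amine-buffered silyl iodide, ozone and a phosphorus ylide, and leaves with fluoride.

Step 8
Reactants: 11 silyl ether dithiolane
Product: 12 (1R,2S,7aS)-1-(tert-butyldimethylsilyloxymethyl)-2,7a-dimethyl-1,2,3,6,7,7a-hexahydro-5H-inden-5-one (enone C5=O, C3a=C4)
Conditions: MeI, CaCO3, MeCN–H2O, 55 °C
Reagents that add atoms: water, O
Why: S-Methylation turns the dithiolane sulfur atoms into leaving groups and water then releases the carbonyl group (alkylative thioketal hydrolysis, well known for Δ4-3-thioketals of steroids), the carbonate buffer keeping the medium neutral so that the silyl ether stays.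

Step 9
Reactants: 12 enone
Product: 13 (1R,2S,3aS,7aR)-1-(tert-butyldimethylsilyloxymethyl)-2,7a-dimethyloctahydro-5H-inden-5-one (cis-hydrindanone, 3a-H β, cis to 7a-Me)
Conditions: H2 (1 atm), Pd/C, EtOAc, rt
Reagents that add atoms: none
Why: Heterogeneous hydrogenation of 7a-methyl-tetrahydroindan-5-ones characteristically delivers hydrogen to C3a on the face of the angular methyl group and gives the cis-hydrindanone, a bias reinforced here by the 2α-methyl group on the opposite face; this sets target C1 with C4 and C7, the future isobutenyl carbon and acid chain, cis on the cyclopentane.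

Step 10
Reactants: 13 cis-hydrindanone
Product: 14 (1R,2S,3aS,7aR)-Δ4 trimethylsilyl enol ether (C4=C5–OSiMe3)
Conditions: TMSCl, NaI, Et3N, MeCN, rt
Reagents that add atoms: chlorotrimethylsilane, C[Si](C)(C)Cl
Why: Silylation with trimethylsilyl iodide made in situ and triethylamine is reversible and gives the thermodynamic enol ether, expected to be the Δ4 isomer because a double bond next to the ring fusion lets the C3a–C7a bond keep the small torsion angle that the cis-fused cyclopentane demands, the bias that also directs enolisation of cis-fused 5β-3-keto steroids towards C4.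

Step 11
Reactants: 14 Δ4 silyl enol ether
Product: 16 formyl methyl ester, via formyl acid 15 (not isolated)
Conditions: O3, CH2Cl2–MeOH, −78 °C; Me2S, −78 °C → rt; then TMSCHN2, toluene–MeOH, 0 °C
Reagents that add atoms: ozone, [O-][O+]=O; (trimethylsilyl)diazomethane, C[Si](C)(C)C=[N+]=[N-]
Why: Ozonolysis of a silyl enol ether with reductive work-up cleaves C4=C5 into an aldehyde and a silyl ester that methanol frees to acid 15, the only other functions (silyl ether, saturated carbons) being inert to ozone at −78 °C, and neutral esterification with the diazoalkane masks the acid without exposing the epimerisable formyl-bearing carbon to base.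

Step 12
Reactants: 16 methyl 3-[(1S,2R,3S,5R)-2-(tert-butyldimethylsilyloxymethyl)-5-formyl-1,3-dimethylcyclopentyl]propanoate
Product: 17 methyl 3-[(1R,2R,3S,5S)-2-(tert-butyldimethylsilyloxymethyl)-1,3-dimethyl-5-(2-methylprop-1-enyl)cyclopentyl]propanoate
Conditions: i-PrPPh3I, n-BuLi, THF, 0 °C; then 16, −78 → 0 °C
Reagents that add atoms: isopropyltriphenylphosphonium iodide, CC(C)[P+](c1ccccc1)(c1ccccc1)c1ccccc1.[I-]
Why: Wittig olefination with the unstabilised isopropylidene ylide, which adds to aldehydes at low temperature far faster than it deprotonates them or attacks a methyl ester, converts CHO into CH=CMe2, and there is little driving force for epimerisation since the C1 epimer would place the formyl group cis to both the C5 methyl and the C4 silyloxymethyl groups.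

Step 13
Reactants: 17 silyl ether ester
Product: 18 methyl 3-[(1R,2R,3S,5S)-2-(hydroxymethyl)-1,3-dimethyl-5-(2-methylprop-1-enyl)cyclopentyl]propanoate
Conditions: TBAF, AcOH, THF, rt
Reagents that add atoms: none
Why: Fluoride cleaves the Si–O bond of the primary silyl ether, and the acetic acid buffer protonates the alkoxide at once so that it cannot lactonise onto the methyl ester.

Step 14
Reactants: 18 hydroxy ester; 19 umbelliferone (7-hydroxy-2H-chromen-2-one)
Product: 20 methyl ferulsinaate (methyl ester of the target, umbelliferyl ether at the C4 CH2)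
Conditions: PPh3, DIAD, THF, 0 °C → rt
Reagents that add atoms: none
Why: Mitsunobu etherification: the acidic 7-hydroxy group of 19 is a good pronucleophile and displaces the oxyphosphonium group at the primary, β-branched but not neopentyl carbon, the usual way of making umbelliferyl ethers of terpenoid alcohols; no stereocentre takes part, and the ester keeps the carboxyl group from competing.

Step 15
Reactants: 20 methyl ferulsinaate
Product: 21 ferulsinaic acid, 3-[(1R,2R,3S,5S)-1,3-dimethyl-5-(2-methylprop-1-enyl)-2-{[(2-oxo-2H-chromen-7-yl)oxy]methyl}cyclopentyl]propanoic acid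
Conditions: LiOH, THF–MeOH–H2O, rt; then 1 M HCl to pH 2
Reagents that add atoms: lithium hydroxide, [Li+].[OH-]
Why: Saponification of the unhindered methyl ester; no stereocentre is α to a carbonyl group, and any coumarin lactone opened by hydroxide gives the (Z)-2-hydroxycinnamate, which closes again on acidification.

Compound list
1 | 2-methylcyclopentane-1,3-dione | CC1C(=O)CCC1=O | starting material
2 | but-3-en-2-one | C=CC(C)=O | starting material
3 | 2-methyl-2-(3-oxobutyl)cyclopentane-1,3-dione | CC(=O)CCC1(C)C(=O)CCC1=O | intermediate
4 | (3aR,7aR)-3a-hydroxy-7a-methylhexahydro-1H-indene-1,5(4H)-dione | O=C1C[C@]2(O)CCC(=O)[C@]2(C)CC1 | intermediate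
5 | (R)-Hajos–Parrish ketone, (7aR)-7a-methyl-2,3,7,7a-tetrahydro-1H-indene-1,5(6H)-dione | C[C@@]12CCC(=O)C=C1CCC2=O | intermediate
6 | (7aR)-5,5-(ethylenedithio)-7a-methyl-2,3,5,6,7,7a-hexahydro-1H-inden-1-one | C[C@@]12CCC3(SCCS3)C=C1CCC2=O | intermediate
7 | (7aR)-5,5-(ethylenedithio)-7a-methyl-5,6,7,7a-tetrahydro-3H-inden-1-yl trifluoromethanesulfonate | C[C@@]12CCC3(SCCS3)C=C1CC=C2OS(=O)(=O)C(F)(F)F | intermediate
8 | methyl (7aR)-5,5-(ethylenedithio)-7a-methyl-5,6,7,7a-tetrahydro-3H-indene-1-carboxylate | C[C@@]12CCC3(SCCS3)C=C1CC=C2C(=O)OC | intermediate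
9 | methyl (1R,2S,7aS)-5,5-(ethylenedithio)-2,7a-dimethyl-2,3,5,6,7,7a-hexahydro-1H-indene-1-carboxylate | C1CSC2(S1)C=C3C[C@H](C)[C@@H](C(=O)OC)[C@]3(C)CC2 | intermediate
10 | [(1R,2S,7aS)-5,5-(ethylenedithio)-2,7a-dimethyl-2,3,5,6,7,7a-hexahydro-1H-inden-1-yl]methanol | C1CSC2(S1)C=C3C[C@H](C)[C@@H](CO)[C@]3(C)CC2 | intermediate
11 | tert-butyldimethylsilyl ether of 10 | C1CSC2(S1)C=C3C[C@H](C)[C@@H](CO[Si](C)(C)C(C)(C)C)[C@]3(C)CC2 | intermediate
12 | (1R,2S,7aS)-1-(tert-butyldimethylsilyloxymethyl)-2,7a-dimethyl-1,2,3,6,7,7a-hexahydro-5H-inden-5-one | O=C1C=C2C[C@H](C)[C@@H](CO[Si](C)(C)C(C)(C)C)[C@]2(C)CC1 | intermediate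
13 | (1R,2S,3aS,7aR)-1-(tert-butyldimethylsilyloxymethyl)-2,7a-dimethyloctahydro-5H-inden-5-one | O=C1C[C@@H]2C[C@H](C)[C@@H](CO[Si](C)(C)C(C)(C)C)[C@]2(C)CC1 | intermediate
14 | (1R,2S,3aS,7aR)-Δ4 trimethylsilyl enol ether of 13 | C[Si](C)(C)OC1=C[C@@H]2C[C@H](C)[C@@H](CO[Si](C)(C)C(C)(C)C)[C@]2(C)CC1 | intermediate
15 | 3-[(1S,2R,3S,5R)-2-(tert-butyldimethylsilyloxymethyl)-5-formyl-1,3-dimethylcyclopentyl]propanoic acid | O=C[C@@H]1C[C@H](C)[C@@H](CO[Si](C)(C)C(C)(C)C)[C@]1(C)CCC(=O)O | intermediate
16 | methyl 3-[(1S,2R,3S,5R)-2-(tert-butyldimethylsilyloxymethyl)-5-formyl-1,3-dimethylcyclopentyl]propanoate | O=C[C@@H]1C[C@H](C)[C@@H](CO[Si](C)(C)C(C)(C)C)[C@]1(C)CCC(=O)OC | intermediate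
17 | methyl 3-[(1R,2R,3S,5S)-2-(tert-butyldimethylsilyloxymethyl)-1,3-dimethyl-5-(2-methylprop-1-enyl)cyclopentyl]propanoate | CC(C)=C[C@@H]1C[C@H](C)[C@@H](CO[Si](C)(C)C(C)(C)C)[C@]1(C)CCC(=O)OC | intermediate
18 | methyl 3-[(1R,2R,3S,5S)-2-(hydroxymethyl)-1,3-dimethyl-5-(2-methylprop-1-enyl)cyclopentyl]propanoate | CC(C)=C[C@@H]1C[C@H](C)[C@@H](CO)[C@]1(C)CCC(=O)OC | intermediate
19 | umbelliferone | O=c1ccc2ccc(O)cc2o1 | starting material
20 | methyl ferulsinaate | CC(C)=C[C@@H]1C[C@H](C)[C@@H](COc2ccc3ccc(=O)oc3c2)[C@]1(C)CCC(=O)OC | intermediate
21 | ferulsinaic acid | CC(C)=C[C@@H]1C[C@H](C)[C@@H](COc2ccc3ccc(=O)oc3c2)[C@]1(C)CCC(=O)O | target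

Total step count: 15. Longest linear sequence: 15 steps (1 → 21); umbelliferone 19 enters as purchased in step 14.

Steps most likely to fail

Step 10. Silylation may follow enolisation towards C6 as well as C4 (poor regioselectivity), and ozonolysis would then cut the wrong bond. The fallback sets out from enone 12 and takes the regiochemistry from the enone itself. Copper hydride-catalysed 1,4-hydrosilylation (cat. [(Ph3P)CuH]6, PhMe2SiH, toluene, rt) puts silicon on the C5 oxygen and hydrogen on C3a. This gives the Δ4 dimethylphenylsilyl enol ether F1, and a Δ5 isomer cannot form. Organocopper reagents are known to add to C3a of such 7a-methylhydrindenones on the face that leads to the cis fusion. The ring fusion would be checked by hydrolysing a sample to 13. Ozonolysis of F1 under the conditions of step 11 returns to the route at 15. This path replaces steps 9 and 10.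

Step 9. Hydrogen may be delivered in part to the α-face (poor facial selectivity, leading to the trans fusion), because the bulky 1β-silyloxymethyl group lies on the face that has to meet the catalyst. Sulfur residues from step 8 may also deactivate palladium. The fallback sets out from alcohol 10. The dithiolane is removed first (MeI, CaCO3, aq MeCN) to give the hydroxy enone F2. Its free β-oriented CH2OH then serves as a directing group in a homogeneous hydrogenation ([Ir(cod)(py)(PCy3)]PF6, H2, CH2Cl2). Hydrogen should reach the β-face of C3a through coordination instead of steric bias and give the cis-fused hydroxy ketone F3. Silylation (TBSCl, imidazole) returns to the route at 13.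

Step 12. The basic ylide may epimerise the formyl-bearing carbon, or the bulky ylide may add only sluggishly to the aldehyde next to the quaternary centre. The fallback sets out from 16 and builds the alkene without strong base. Dibromo-olefination (CBr4, PPh3, Zn, CH2Cl2, 0 °C, the first stage of the Corey–Fuchs sequence) gives the 2,2-dibromovinyl ester F4. A double Negishi methylation (Me2Zn, Pd(dppf)Cl2 cat., THF) then replaces both bromine atoms, tolerates the methyl ester, and returns to the route at 17.

Further compounds
F1 | step 10 | (1R,2S,3aS,7aR)-Δ4 dimethylphenylsilyl enol ether of 13 | C[Si](C)(c1ccccc1)OC1=C[C@@H]2C[C@H](C)[C@@H](CO[Si](C)(C)C(C)(C)C)[C@]2(C)CC1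
F2 | step 9 | (1R,2S,7aS)-1-(hydroxymethyl)-2,7a-dimethyl-1,2,3,6,7,7a-hexahydro-5H-inden-5-one | O=C1C=C2C[C@H](C)[C@@H](CO)[C@]2(C)CC1
F3 | step 9 | (1R,2S,3aS,7aR)-1-(hydroxymethyl)-2,7a-dimethyloctahydro-5H-inden-5-one | O=C1C[C@@H]2C[C@H](C)[C@@H](CO)[C@]2(C)CC1
F4 | step 12 | methyl 3-[2-(tert-butyldimethylsilyloxymethyl)-5-(2,2-dibromovinyl)-1,3-dimethylcyclopentyl]propanoate, ring configuration as in 17 | BrC(Br)=C[C@@H]1C[C@H](C)[C@@H](CO[Si](C)(C)C(C)(C)C)[C@]1(C)CCC(=O)OC
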